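## Structural features

Moracin Q (25) is a 2-arylbenzofuran in which benzo ring A and furan ring B share the C3a–C7a bond and a 3,5-dihydroxyphenyl ring C sits on C2 (benzofuran locants O1, C2, C3, C3a, C4–C7, C7a are used throughout). Ring A carries three different neighbours in a row next to the ring fusion: a 3-methyl-2-oxobutyl chain on C4, a methoxy group on C5 and a free hydroxyl on C6, with hydrogen on C7. The target has no stereocentre, and the route passes through isolated, racemic centres only (the ester α-carbon in 5, 6, 7, 9 and 12–15, C6 of 17, the boron- or hydroxyl-bearing carbon of 22 and 23), each of which is erased later, so no two stereocentres are ever adjacent. Fragile groups are the three phenols and the electron-rich benzofuran (oxidation), the ketone with its doubly activated CH2, and, on the way, the acid-labile benzyl enol ether and the acid-sensitive furan. The real difficulty is the regiocontrolled placement of the contiguous C4 chain, C5–OMe and C6–OH with the two oxygens told apart, not the furan or the biaryl bond. The key step uses the furan C3a=C7a double bond as the cis-locked central bond of a hexatriene whose ends are a ketene (C5=C4, carrying the side chain and the future C5 oxygen) and an enol ether (C7=C6, carrying the future C6 oxygen), so that forming C5–C6 closes ring A with every substituent already in place.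

## Logic of the disconnections

**25 to 24.** The three O–benzyl bonds are cut last in the forward sense. One protecting group covers the C6 oxygen and both ring C oxygens, so 24 is a fully masked, oxidation-stable form of 25. The forward step must cleave three aryl benzyl ethers without reducing the C2=C3 bond or the ketone.

**24 to 23 to 21 (through 22).** The C=O of the side chain is traced back to a carbinol and then to the C=C of a prenyl group. The oxygen is introduced on the alkene carbon next to the benzylic CH2. The gain is that the side chain travels through base, heat and palladium chemistry as an inert olefin that is installed by a simple alkylation. The demand is anti-Markovnikov hydration of a trisubstituted alkene that leaves the benzofuran untouched, followed by a mild oxidation.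

**21 to 19 (through 20).** The C5 O–CH3 bond is cut and replaced by the O–acetyl bond of 19. C5 is the only oxygen that arrives acylated, so it can be exchanged for methyl while C6 stays benzylated. The demand is ester cleavage and O-alkylation of a phenol flanked on both sides.

**19 to 14 (through 18, 17, 16 and 15).** The C5–C6 bond of ring A is cut. Ring A opens to a furan that carries the acid side arm on one carbon and the enol ether on the next. This turns a pentasubstituted benzene problem into a 2,3,5-trisubstituted furan, and the two ring A oxygens come from different sources (carboxyl group and enol ether). The forward step must generate 16 without destroying the enol ether and must close by the six-electron path only.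

**14 to 12 (through 13), and 12 to 9 + 10 (through 11).** The acid is taken back to its methyl ester, and the C7=C6 double bond is cut by a carbonyl olefination into 9 and 10. This brings in C6 together with its benzyl-protected oxygen in one operation. The demands are E geometry, addition to the aldehyde faster than proton transfer from the ester α-position, and a hydrolysis and work-up that the enol ether survives.

**9 to 7 + 8.** The bond between the furan α-carbon (the future C2) and ring C is cut. In 7 the formyl group blocks one α-position, so C–H arylation can only occur at the other. Doing this after the formylation keeps the electron-rich ring C away from the formylating electrophile. The demand is site-selective C–H arylation that spares the prenyl alkene and the aldehyde.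

**7 to 5 (through 6).** The bond from the furan α-carbon next to the side arm to the formyl carbon (the future C7a–C7 bond) is cut. Electrophilic formylation of a 3-substituted furan is the forward step, and it must go to the α-carbon adjacent to the substituent.

**5 to 2 + 3 (through 4), and 2 to 1.** The bond from the ester α-carbon to the allylic CH2 (the future C4–side-chain bond) is cut, giving the enolate alkylation of 2 with 3. Compound 2 comes from 1 by esterification. The demand is clean mono-alkylation at the primary allylic carbon.

## Other disconnections considered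

Alternative 1: The cut removes the C4–CH2 bond of the side chain and the C3a–C3 bond. Ring A is taken as a pre-formed arene, 1-(benzyloxy)-4-iodo-2-methoxy-5-(methoxymethoxy)benzene A1, and the furan stays open.

- Forward key step: a Catellani reaction (Pd(OAc)2, a triarylphosphine, norbornene, K2CO3) would join A1 with 2-isopropyloxirane A2 and 1,3-bis(benzyloxy)-5-ethenylbenzene A3. The sequence is oxidative addition at the C3a iodide, norbornene insertion, palladation of the neighbouring C4–H, opening of A2 at its CH2 end by the palladacycle, norbornene extrusion and a terminating Heck reaction with A3. The product would be stilbene carbinol A4, with no ring closed.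
- In its favour: three pieces and two skeletal bonds in one flask; the ring A pattern is simply carried in A1; the side chain arrives as the carbinol, one oxidation from the ketone. On convergence and on side-chain economy (no alkene hydration) it is the better of the two plans.
- Against it here: the only ortho C–H of A1 is C4–H, wedged between the iodide and the C5 methoxy group, so the palladacycle must form at a doubly flanked site. Direct Heck coupling of A1 with A3 or retention of norbornene can take over there. A4 is still four operations from 25 (acetal cleavage, oxidative O1–C2 closure, carbinol oxidation, debenzylation), and the free carbinol is a competing nucleophile during the oxidative furan closure.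
- Comparison: structurally both plans fix ring A without ambiguity, alternative 1 by purchase and the ortho rule, the chosen plan by the origin of each atom. Mechanistically the chosen closure is one intramolecular pericyclic event, whereas the Catellani step is a multicomponent catalytic cycle with several exits and is the less predictable. In step count alternative 1 is judged equal or somewhat shorter (about eight to nine operations including A1 and A3, against eleven), which is its advantage.

Alternative 2: The cut is the O1–C7a bond. The precursor is the deoxybenzoin A5, whose ketone oxygen becomes O1.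

- Forward key step: FeCl3 would oxidise the electron-rich ring (the C5 methoxy group is para to C7a), the enol oxygen would add to C7a, and loss of two electrons and two protons would give benzofuran ester A6.
- In its favour: no phenol has to be installed or protected at C7a; closure can only occur at C7a because C4 is blocked; the reagent is cheap. C5 already carries its methyl ether, so the acetate-to-methyl exchange of the chosen route is not needed, and on that point it is the better plan.
- Against it here: FeCl3 is both a Lewis acid and an oxidant towards benzyl ethers, the 3,5-dialkoxyphenyl ring and the doubly activated CH2 of A5, so debenzylation, chlorination or oxidative coupling may compete. A5 is a 1,2,3,4-tetrasubstituted benzene with two different CH2–carbonyl arms on neighbouring carbons, which is the same contiguous-substitution problem in another form. A6 still needs conversion of the ester into the isopropyl ketone without over-addition before debenzylation.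
- Comparison: structurally it is the equal of the chosen plan in regiochemical certainty at the closure, but it postpones the ring A pattern instead of creating it. Mechanistically an oxidative Lewis-acidic closure in the presence of three benzyl ethers is judged less compatible than a thermal electrocyclisation. On step economy it is expected to be longer, because both A5 and the side chain need extra operations.

Alternative 3: The cut is the furan C2=C3 double bond. The precursor is phosphonium salt A7, in which the future C3 carries phosphorus and O1 carries the 3,5-bis(benzyloxy)benzoyl group.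

- Forward key step: Et3N in hot toluene would form the ylide at C3, which attacks the ester carbonyl on O1. Collapse of the oxaphosphetane with loss of the phosphine oxide closes the furan and gives A8, the same compound as 21.
- In its favour: the intramolecular Wittig closure is an established, mild way to 2-arylbenzofurans that tolerates benzyl ethers and a prenyl group. It is judged more reliable than the key step of the chosen route, and this is the point on which it is the better. It reaches the C5 methyl ether directly, and the endgame from A8 would be the same as steps 9 to 11.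
- Against it here: all the difficulty moves into A7, a pentasubstituted benzene in which prenyl, methoxy, benzyloxy, acyloxy and phosphoniomethyl groups must stand in a fixed order. C-prenylation next to oxygen is prone to O-alkylation and to reverse-prenyl products, so a long arene synthesis would be needed.
- Comparison: structurally the chosen plan creates the ring A pattern in the bond-forming event, whereas alternative 3 must build it beforehand. Mechanistically it is polar, stepwise and well precedented against pericyclic and less precedented. In step economy the two are equal from 21 onward, but making A7 is expected to cost more operations than the eight that lead to 21.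

Key step: step 7

Assumption: the Wittig olefination of step 5 is expected to form both enol ether geometries; the route is written for the E isomer, isolated by chromatography on base-washed silica.

## Route

Step 1
Reactants: 1 2-(furan-3-yl)acetic acid
Product: 2 methyl 2-(furan-3-yl)acetate
Conditions: MeI, K2CO3, DMF, rt
Reagents that add atoms: iodomethane CI
Why: SN2 O-methylation of the acid under carbonate base; the non-acidic conditions spare the acid-sensitive furan.

Step 2
Reactants: 2 methyl 2-(furan-3-yl)acetate; 3 1-bromo-3-methylbut-2-ene
Product: 5 methyl 2-(furan-3-yl)-5-methylhex-4-enoate (racemic), via lithium enolate 4 (not isolated)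
Conditions: LiN(iPr)2, THF, −78 °C; then 3, −78 → 0 °C
Reagents that add atoms: none
Why: Ester enolate alkylation; 4 attacks the primary allylic carbon of 3 by SN2, and the new stereocentre is formed as a racemate that is destroyed in step 7.

Step 3
Reactants: 5 methyl 2-(furan-3-yl)-5-methylhex-4-enoate
Product: 7 methyl 2-(2-formylfuran-3-yl)-5-methylhex-4-enoate (racemic), via iminium chloride 6 (not isolated)
Conditions: POCl3, DMF, 0 °C → rt; then aq. NaOAc
Reagents that add atoms: N,N-dimethylformamide CN(C)C=O; water O
Why: Vilsmeier–Haack formylation; a 3-alkylfuran is attacked preferentially at the α-carbon next to the substituent, and 6 (drawn as the chloride) is hydrolysed on buffered work-up. The isolated trisubstituted alkene is far less nucleophilic than the furan, and formylating before the arylation keeps ring C away from the electrophile.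

Step 4
Reactants: 7 methyl 2-(2-formylfuran-3-yl)-5-methylhex-4-enoate; 8 1-bromo-3,5-bis(benzyloxy)benzene
Product: 9 methyl 2-{5-[3,5-bis(benzyloxy)phenyl]-2-formylfuran-3-yl}-5-methylhex-4-enoate (racemic)
Conditions: Pd(OAc)2 (5 mol%), PCy3·HBF4 (10 mol%), PivOH (30 mol%), K2CO3, DMA, 100 °C
Reagents that add atoms: none
Why: Palladium-catalysed direct C–H arylation by carboxylate-assisted concerted metalation–deprotonation, well known for 2-formylfurans; the formyl group blocks one α-position, so only the remaining α C–H reacts, and the hindered trisubstituted alkene is a poor Heck acceptor.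

Step 5
Reactants: 9 methyl 2-{5-[3,5-bis(benzyloxy)phenyl]-2-formylfuran-3-yl}-5-methylhex-4-enoate; 10 (benzyloxymethyl)triphenylphosphonium chloride
Product: 12 methyl 2-{2-[(E)-2-(benzyloxy)ethenyl]-5-[3,5-bis(benzyloxy)phenyl]furan-3-yl}-5-methylhex-4-enoate (racemic), via phosphorus ylide 11 (not isolated)
Conditions: 10, NaN(SiMe3)2, THF, 0 °C; then 9, −78 °C → rt; E isomer by chromatography (SiO2, 1% Et3N)
Reagents that add atoms: none
Why: Wittig olefination with the non-stabilised alkoxymethylene ylide 11 turns the aldehyde into the benzyl enol ether, bringing in C6 with its protected oxygen. Such ylides are not strongly stereoselective, so the E isomer is separated, and the low temperature favours carbonyl addition over proton transfer from the ester α-position.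

Step 6
Reactants: 12 methyl 2-{2-[(E)-2-(benzyloxy)ethenyl]-5-[3,5-bis(benzyloxy)phenyl]furan-3-yl}-5-methylhex-4-enoate
Product: 14 2-{2-[(E)-2-(benzyloxy)ethenyl]-5-[3,5-bis(benzyloxy)phenyl]furan-3-yl}-5-methylhex-4-enoic acid (racemic), via lithium carboxylate 13 (not isolated)
Conditions: LiOH, THF/MeOH/H2O, rt; then AcOH to pH 5, 0 °C
Reagents that add atoms: lithium hydroxide [Li+].[OH-]
Why: Saponification to 13; the enol ether is stable to base, and acidification with a weak acid only to pH 5 in the cold frees the acid without hydrolysing it. 14 is used at once.

Step 7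
Reactants: 14 2-{2-[(E)-2-(benzyloxy)ethenyl]-5-[3,5-bis(benzyloxy)phenyl]furan-3-yl}-5-methylhex-4-enoic acid
Product: 19 6-(benzyloxy)-2-[3,5-bis(benzyloxy)phenyl]-4-(3-methylbut-2-enyl)benzofuran-5-yl acetate, via mixed anhydride 15 (not isolated), via dienylketene 16 (not isolated), via cyclohexadienone 17 (not isolated), via phenol 18 (not isolated)
Conditions: Ac2O, NaOAc, 130 °C (N2)
Reagents that add atoms: acetic anhydride CC(=O)OC(C)=O
Why: Ac2O converts the acid into mixed anhydride 15, and acetate removes the acidic hydrogen α to the furan so that acetic acid is lost and ketene 16 forms. In 16 the ketene C5=C4 bond, the furan C3a=C7a bond and the enol ether C7=C6 bond make up a hexatriene whose central bond is held cis by the ring; thermal disrotatory six-electron electrocyclisation joins C5 to C6 and closes the six-membered ring A as cyclohexadienone 17. The closest known reaction type is the Stobbe-type benzannulation of unsaturated acids in hot Ac2O/NaOAc, together with the electrocyclisation of dienylketenes in ketene-based phenol annulations. The only stereocentre formed, C6 of 17, is transient: loss of the C6 hydrogen and enolisation restore the aromatic furan and give phenol 18, so nothing has to be controlled. 18 is acetylated in the same medium to 19, which also shields the electron-rich phenol from oxidation. The step needs periselectivity for six-electron closure over [2+2] addition of the ketene to the enol ether or acylation at C7; the ring-enforced cis geometry and the E enol ether put only C6 within reach of the ketene carbon, and the competing modes would build strained four- or five-membered rings onto the furan. The acetate buffer keeps the medium only weakly acidic, which the benzyl enol ether and the prenyl group should tolerate for the time needed.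

Step 8
Reactants: 19 6-(benzyloxy)-2-[3,5-bis(benzyloxy)phenyl]-4-(3-methylbut-2-enyl)benzofuran-5-yl acetate
Product: 21 6-(benzyloxy)-2-[3,5-bis(benzyloxy)phenyl]-5-methoxy-4-(3-methylbut-2-enyl)benzofuran, via potassium phenolate 20 (not isolated)
Conditions: K2CO3 (excess), MeOH/THF, rt (N2); evaporate; then MeI, DMF, rt
Reagents that add atoms: iodomethane CI
Why: Carbonate-mediated transesterification with methanol cleaves the aryl acetate and leaves the phenol as its potassium salt 20, which is O-methylated in the same flask by SN2 reaction with MeI (Williamson ether synthesis); C5 is the only acylated oxygen, so it alone becomes the methyl ether.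

Step 9
Reactants: 21 6-(benzyloxy)-2-[3,5-bis(benzyloxy)phenyl]-5-methoxy-4-(3-methylbut-2-enyl)benzofuran
Product: 23 1-{6-(benzyloxy)-2-[3,5-bis(benzyloxy)phenyl]-5-methoxybenzofuran-4-yl}-3-methylbutan-2-ol (racemic), via alkylborane 22 (not isolated)
Conditions: BH3·THF, THF, 0 °C → rt; then NaOH, H2O2, H2O, 0 °C → rt
Reagents that add atoms: hydrogen peroxide OO
Why: Hydroboration–oxidation; boron adds to the less substituted alkene carbon to give 22 (drawn as the monoalkylborane), and oxidation with retention places the hydroxyl next to the benzylic CH2. The aromatic C2=C3 bond is much less reactive towards borane than the isolated alkene, and the racemic carbinol centre is removed in step 10.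

Step 10
Reactants: 23 1-{6-(benzyloxy)-2-[3,5-bis(benzyloxy)phenyl]-5-methoxybenzofuran-4-yl}-3-methylbutan-2-ol
Product: 24 1-{6-(benzyloxy)-2-[3,5-bis(benzyloxy)phenyl]-5-methoxybenzofuran-4-yl}-3-methylbutan-2-one
Conditions: DMP, CH2Cl2, 0 °C → rt
Reagents that add atoms: none
Why: Periodinane oxidation of the secondary alcohol to the ketone under mild conditions that leave the electron-rich benzofuran and the benzyl ethers untouched.

Step 11
Reactants: 24 1-{6-(benzyloxy)-2-[3,5-bis(benzyloxy)phenyl]-5-methoxybenzofuran-4-yl}-3-methylbutan-2-one
Product: 25 moracin Q, 1-[2-(3,5-dihydroxyphenyl)-6-hydroxy-5-methoxybenzofuran-4-yl]-3-methylbutan-2-one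
Conditions: H2 (1 atm), Pd/C, EtOAc/MeOH, rt
Reagents that add atoms: none
Why: Catalytic hydrogenolysis of three aryl benzyl ethers; at 1 atm and room temperature O-benzyl cleavage should be much faster than reduction of the aromatic benzofuran or of the non-conjugated ketone, and the reaction is stopped once debenzylation is complete.

## Compound list

1 | 2-(furan-3-yl)acetic acid | OC(=O)Cc1ccoc1 | starting material
2 | methyl 2-(furan-3-yl)acetate | COC(=O)Cc1ccoc1 | intermediate
3 | 1-bromo-3-methylbut-2-ene | CC(C)=CCBr | starting material
4 | lithium 2-(furan-3-yl)-1-methoxyethen-1-olate (lithium enolate of 2) | [Li+].COC([O-])=Cc1ccoc1 | intermediate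
5 | methyl 2-(furan-3-yl)-5-methylhex-4-enoate (racemic) | COC(=O)C(CC=C(C)C)c1ccoc1 | intermediate
6 | {[3-(1-methoxy-5-methyl-1-oxohex-4-en-2-yl)furan-2-yl]methylidene}dimethylammonium chloride (racemic) | [Cl-].COC(=O)C(CC=C(C)C)c1ccoc1C=[N+](C)C | intermediate
7 | methyl 2-(2-formylfuran-3-yl)-5-methylhex-4-enoate (racemic) | COC(=O)C(CC=C(C)C)c1ccoc1C=O | intermediate
8 | 1-bromo-3,5-bis(benzyloxy)benzene | Brc1cc(OCc2ccccc2)cc(OCc2ccccc2)c1 | starting material
9 | methyl 2-{5-[3,5-bis(benzyloxy)phenyl]-2-formylfuran-3-yl}-5-methylhex-4-enoate (racemic) | COC(=O)C(CC=C(C)C)c1cc(-c2cc(OCc3ccccc3)cc(OCc3ccccc3)c2)oc1C=O | intermediate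
10 | (benzyloxymethyl)triphenylphosphonium chloride | [Cl-].C(OCc1ccccc1)[P+](c1ccccc1)(c1ccccc1)c1ccccc1 | starting material
11 | (benzyloxymethylidene)triphenylphosphorane | C(OCc1ccccc1)=P(c1ccccc1)(c1ccccc1)c1ccccc1 | intermediate
12 | methyl 2-{2-[(E)-2-(benzyloxy)ethenyl]-5-[3,5-bis(benzyloxy)phenyl]furan-3-yl}-5-methylhex-4-enoate (racemic) | COC(=O)C(CC=C(C)C)c1cc(-c2cc(OCc3ccccc3)cc(OCc3ccccc3)c2)oc1/C=C/OCc1ccccc1 | intermediate
13 | lithium 2-{2-[(E)-2-(benzyloxy)ethenyl]-5-[3,5-bis(benzyloxy)phenyl]furan-3-yl}-5-methylhex-4-enoate (racemic) | [Li+].[O-]C(=O)C(CC=C(C)C)c1cc(-c2cc(OCc3ccccc3)cc(OCc3ccccc3)c2)oc1/C=C/OCc1ccccc1 | intermediate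
14 | 2-{2-[(E)-2-(benzyloxy)ethenyl]-5-[3,5-bis(benzyloxy)phenyl]furan-3-yl}-5-methylhex-4-enoic acid (racemic) | CC(C)=CCC(C(=O)O)c1cc(-c2cc(OCc3ccccc3)cc(OCc3ccccc3)c2)oc1/C=C/OCc1ccccc1 | intermediate
15 | acetic 2-{2-[(E)-2-(benzyloxy)ethenyl]-5-[3,5-bis(benzyloxy)phenyl]furan-3-yl}-5-methylhex-4-enoic anhydride (racemic) | CC(=O)OC(=O)C(CC=C(C)C)c1cc(-c2cc(OCc3ccccc3)cc(OCc3ccccc3)c2)oc1/C=C/OCc1ccccc1 | intermediate
16 | 2-{2-[(E)-2-(benzyloxy)ethenyl]-5-[3,5-bis(benzyloxy)phenyl]furan-3-yl}-5-methylhexa-1,4-dien-1-one (dienylketene) | CC(C)=CCC(=C=O)c1cc(-c2cc(OCc3ccccc3)cc(OCc3ccccc3)c2)oc1/C=C/OCc1ccccc1 | intermediate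
17 | 6-(benzyloxy)-2-[3,5-bis(benzyloxy)phenyl]-4-(3-methylbut-2-enyl)benzofuran-5(6H)-one (racemic) | CC(C)=CCC1=C2C=C(c3cc(OCc4ccccc4)cc(OCc4ccccc4)c3)OC2=CC(OCc2ccccc2)C1=O | intermediate
18 | 6-(benzyloxy)-2-[3,5-bis(benzyloxy)phenyl]-4-(3-methylbut-2-enyl)benzofuran-5-ol | CC(C)=CCc1c(O)c(OCc2ccccc2)cc2oc(-c3cc(OCc4ccccc4)cc(OCc4ccccc4)c3)cc12 | intermediate
19 | 6-(benzyloxy)-2-[3,5-bis(benzyloxy)phenyl]-4-(3-methylbut-2-enyl)benzofuran-5-yl acetate | CC(C)=CCc1c(OC(C)=O)c(OCc2ccccc2)cc2oc(-c3cc(OCc4ccccc4)cc(OCc4ccccc4)c3)cc12 | intermediate
20 | potassium 6-(benzyloxy)-2-[3,5-bis(benzyloxy)phenyl]-4-(3-methylbut-2-enyl)benzofuran-5-olate | [K+].CC(C)=CCc1c([O-])c(OCc2ccccc2)cc2oc(-c3cc(OCc4ccccc4)cc(OCc4ccccc4)c3)cc12 | intermediate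
21 | 6-(benzyloxy)-2-[3,5-bis(benzyloxy)phenyl]-5-methoxy-4-(3-methylbut-2-enyl)benzofuran | COc1c(OCc2ccccc2)cc2oc(-c3cc(OCc4ccccc4)cc(OCc4ccccc4)c3)cc2c1CC=C(C)C | intermediate
22 | {1-[6-(benzyloxy)-2-[3,5-bis(benzyloxy)phenyl]-5-methoxybenzofuran-4-yl]-3-methylbutan-2-yl}borane (racemic) | COc1c(OCc2ccccc2)cc2oc(-c3cc(OCc4ccccc4)cc(OCc4ccccc4)c3)cc2c1CC(B)C(C)C | intermediate
23 | 1-{6-(benzyloxy)-2-[3,5-bis(benzyloxy)phenyl]-5-methoxybenzofuran-4-yl}-3-methylbutan-2-ol (racemic) | COc1c(OCc2ccccc2)cc2oc(-c3cc(OCc4ccccc4)cc(OCc4ccccc4)c3)cc2c1CC(O)C(C)C | intermediate
24 | 1-{6-(benzyloxy)-2-[3,5-bis(benzyloxy)phenyl]-5-methoxybenzofuran-4-yl}-3-methylbutan-2-one | COc1c(OCc2ccccc2)cc2oc(-c3cc(OCc4ccccc4)cc(OCc4ccccc4)c3)cc2c1CC(=O)C(C)C | intermediate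
25 | moracin Q, 1-[2-(3,5-dihydroxyphenyl)-6-hydroxy-5-methoxybenzofuran-4-yl]-3-methylbutan-2-one | COc1c(O)cc2oc(-c3cc(O)cc(O)c3)cc2c1CC(=O)C(C)C | target

## Step count and least certain steps

Total step count: 11. Longest linear sequence: 11 steps (1 to 25); 3, 8 and 10 enter as purchased building blocks.

**Step 7 (key step).** What may go wrong: acetolysis or acid-catalysed hydration of the benzyl enol ether in hot Ac2O/AcOH before the ketene is formed; slow elimination from the mixed anhydride so that furan decomposition competes; or capture of the ketene by acetate or by the product phenol instead of ring closure. The cause is that the medium is hot and weakly acidic while the enol ether is acid-labile. Fallback, which reaches the ketene by another route and avoids hot acid: starting from 14, the acid is converted under neutral conditions with 1-chloro-N,N,2-trimethylprop-1-en-1-amine in CH2Cl2 at 0 °C into 2-{2-[(E)-2-(benzyloxy)ethenyl]-5-[3,5-bis(benzyloxy)phenyl]furan-3-yl}-5-methylhex-4-enoyl chloride F1. Slow addition of F1 to Et3N in toluene at 20–60 °C under high dilution generates 16 by dehydrochlorination; electrocyclisation to 17 and tautomerisation then give phenol 18, which is not acetylated. After removal of the solvent, 18 is stirred with K2CO3 in DMF to give phenolate 20. The route is rejoined at 20 (addition of MeI as in step 8), and acetate 19 is bypassed.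

**Step 3.** What may go wrong: loss of site selectivity between the two furan α-positions, because the branched side arm crowds the carbon next to it; and addition of hydrogen chloride to, or cation–olefin reactions of, the prenyl alkene in the chlorophosphate medium. Fallback, a change of sequence with a protecting group: starting from 2, which has a smaller side arm and no alkene, Vilsmeier–Haack formylation gives methyl 2-(2-formylfuran-3-yl)acetate F2. The aldehyde is masked with HC(OMe)3/MeOH and a catalytic pyridinium sulfonate as methyl 2-[2-(dimethoxymethyl)furan-3-yl]acetate F3. Enolate alkylation with 3 as in step 2 gives methyl 2-[2-(dimethoxymethyl)furan-3-yl]-5-methylhex-4-enoate F4, and mild aqueous acid (acetone/H2O, rt) releases the aldehyde. The route is rejoined at 7.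

**Step 5.** What may go wrong: poor geometric control in oxaphosphetane formation by a non-stabilised alkoxy ylide, so that much material is lost on separation; and proton transfer from the doubly activated ester α-position to the basic ylide, which stalls the addition. Fallback, a stereoconvergent plan in place of separation: the C6=C7 geometry is erased when 17 aromatises, so, starting from 9, the crude olefination mixture is carried on unseparated. It contains 12 together with methyl 2-{2-[(Z)-2-(benzyloxy)ethenyl]-5-[3,5-bis(benzyloxy)phenyl]furan-3-yl}-5-methylhex-4-enoate F5. Saponification as in step 6 gives 14 together with 2-{2-[(Z)-2-(benzyloxy)ethenyl]-5-[3,5-bis(benzyloxy)phenyl]furan-3-yl}-5-methylhex-4-enoic acid F6, and the mixture is heated as in step 7. F6 should pass through the Z mixed anhydride F7 and the Z dienylketene F8, whose closure is expected to be slower because the benzyloxy group points inward, to the same cyclohexadienone 17. Both series meet at 17.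

**Step 9.** What may go wrong: competing addition of borane to the electron-rich benzofuran C2=C3 bond, or incomplete oxidation of a hindered organoborane, both lowering the amount of carbinol. Fallback, an oxidation-state-neutral route to the ketone without boron: starting from 21, epoxidation of the trisubstituted alkene (mCPBA, NaHCO3, CH2Cl2, 0 °C) gives 6-(benzyloxy)-2-[3,5-bis(benzyloxy)phenyl]-4-[(3,3-dimethyloxiran-2-yl)methyl]-5-methoxybenzofuran F9. A Meinwald rearrangement (BF3·OEt2, CH2Cl2, −78 °C; opening at the tertiary carbon, then 1,2-hydride shift) gives the isopropyl ketone directly. The route is rejoined at 24, and step 10 is not needed.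

**Step 11.** What may go wrong: over-reduction, namely saturation of the furan C2=C3 bond or reduction of the ketone, while the last benzyl ether is still being cleaved. Fallback, Lewis-acid debenzylation in place of hydrogenation: starting from 24, BCl3 with pentamethylbenzene as cation scavenger in CH2Cl2 at −78 °C cleaves the three benzyl ethers while the aryl methyl ether should survive at this temperature. The route is rejoined at 25, and no new compound arises on this path.

## Further compounds

F1 | step 7 | 2-{2-[(E)-2-(benzyloxy)ethenyl]-5-[3,5-bis(benzyloxy)phenyl]furan-3-yl}-5-methylhex-4-enoyl chloride (racemic) | CC(C)=CCC(C(=O)Cl)c1cc(-c2cc(OCc3ccccc3)cc(OCc3ccccc3)c2)oc1/C=C/OCc1ccccc1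
F2 | step 3 | methyl 2-(2-formylfuran-3-yl)acetate | COC(=O)Cc1ccoc1C=O
F3 | step 3 | methyl 2-[2-(dimethoxymethyl)furan-3-yl]acetate | COC(=O)Cc1ccoc1C(OC)OC
F4 | step 3 | methyl 2-[2-(dimethoxymethyl)furan-3-yl]-5-methylhex-4-enoate (racemic) | COC(=O)C(CC=C(C)C)c1ccoc1C(OC)OC
F5 | step 5 | methyl 2-{2-[(Z)-2-(benzyloxy)ethenyl]-5-[3,5-bis(benzyloxy)phenyl]furan-3-yl}-5-methylhex-4-enoate (racemic) | COC(=O)C(CC=C(C)C)c1cc(-c2cc(OCc3ccccc3)cc(OCc3ccccc3)c2)oc1/C=C\OCc1ccccc1
F6 | step 5 | 2-{2-[(Z)-2-(benzyloxy)ethenyl]-5-[3,5-bis(benzyloxy)phenyl]furan-3-yl}-5-methylhex-4-enoic acid (racemic) | CC(C)=CCC(C(=O)O)c1cc(-c2cc(OCc3ccccc3)cc(OCc3ccccc3)c2)oc1/C=C\OCc1ccccc1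
F7 | step 5 | acetic 2-{2-[(Z)-2-(benzyloxy)ethenyl]-5-[3,5-bis(benzyloxy)phenyl]furan-3-yl}-5-methylhex-4-enoic anhydride (racemic) | CC(=O)OC(=O)C(CC=C(C)C)c1cc(-c2cc(OCc3ccccc3)cc(OCc3ccccc3)c2)oc1/C=C\OCc1ccccc1
F8 | step 5 | 2-{2-[(Z)-2-(benzyloxy)ethenyl]-5-[3,5-bis(benzyloxy)phenyl]furan-3-yl}-5-methylhexa-1,4-dien-1-one | CC(C)=CCC(=C=O)c1cc(-c2cc(OCc3ccccc3)cc(OCc3ccccc3)c2)oc1/C=C\OCc1ccccc1
F9 | step 9 | 6-(benzyloxy)-2-[3,5-bis(benzyloxy)phenyl]-4-[(3,3-dimethyloxiran-2-yl)methyl]-5-methoxybenzofuran (racemic) | COc1c(OCc2ccccc2)cc2oc(-c3cc(OCc4ccccc4)cc(OCc4ccccc4)c3)cc2c1CC1OC1(C)C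
F0 | step 11 | none | none
A1 | alternative 1 | 1-(benzyloxy)-4-iodo-2-methoxy-5-(methoxymethoxy)benzene | COCOc1cc(OCc2ccccc2)c(OC)cc1I
A2 | alternative 1 | 2-isopropyloxirane (racemic) | CC(C)C1CO1
A3 | alternative 1 | 1,3-bis(benzyloxy)-5-ethenylbenzene | C=Cc1cc(OCc2ccccc2)cc(OCc2ccccc2)c1
A4 | alternative 1 | 1-{3-(benzyloxy)-6-[(E)-2-(3,5-bis(benzyloxy)phenyl)ethenyl]-2-methoxy-5-(methoxymethoxy)phenyl}-3-methylbutan-2-ol (racemic) | COCOc1cc(OCc2ccccc2)c(OC)c(CC(O)C(C)C)c1/C=C/c1cc(OCc2ccccc2)cc(OCc2ccccc2)c1
A5 | alternative 2 | methyl 2-{3-(benzyloxy)-6-[2-(3,5-bis(benzyloxy)phenyl)-2-oxoethyl]-2-methoxyphenyl}acetate | COC(=O)Cc1c(OC)c(OCc2ccccc2)ccc1CC(=O)c1cc(OCc2ccccc2)cc(OCc2ccccc2)c1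
A6 | alternative 2 | methyl 2-{6-(benzyloxy)-2-[3,5-bis(benzyloxy)phenyl]-5-methoxybenzofuran-4-yl}acetate | COC(=O)Cc1c(OC)c(OCc2ccccc2)cc2oc(-c3cc(OCc4ccccc4)cc(OCc4ccccc4)c3)cc12
A7 | alternative 3 | {[4-(benzyloxy)-2-{[3,5-bis(benzyloxy)benzoyl]oxy}-5-methoxy-6-(3-methylbut-2-enyl)phenyl]methyl}triphenylphosphonium bromide | [Br-].COc1c(OCc2ccccc2)cc(OC(=O)c2cc(OCc3ccccc3)cc(OCc3ccccc3)c2)c(C[P+](c2ccccc2)(c2ccccc2)c2ccccc2)c1CC=C(C)C
A8 | alternative 3 | 6-(benzyloxy)-2-[3,5-bis(benzyloxy)phenyl]-5-methoxy-4-(3-methylbut-2-enyl)benzofuran (identical with 21) | COc1c(OCc2ccccc2)cc2oc(-c3cc(OCc4ccccc4)cc(OCc4ccccc4)c3)cc2c1CC=C(C)C
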